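**Retrosynthetic overview**

- Feature: on ring A the C5 hydroxyl and the C8 methoxyl are para, the pattern of a reduced para-quinone monoketal, and C8 is the only ring A carbon bearing hydrogen in the 5-hydroxy-6,7-dimethoxyflavone.
- Gardenin C ⇐ ester methanolysis ⇐ zinc reduction (loss of one methanol) of the 8,8-dimethoxy-5-oxo monoketal ⇐ anodic double methoxylation at C8 (two molecules of methanol) of the 3'-O-pivaloyl 5-hydroxy-6,7-dimethoxyflavone.
- That flavone ⇐ chelation-directed 5-O-demethylation ⇐ 3'-O-pivaloylation of the 3'-hydroxy-5,6,7,4',5'-pentamethoxyflavone ⇐ I2/DMSO cyclization of the chalcone from C-acetylated 3,4,5-trimethoxyphenol and 3-hydroxy-4,5-dimethoxybenzaldehyde.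
- Ring order: rings A and B come from the two bought arenes, ring C (the pyranone) is closed in step 3, and the key step closes no ring.

Key step: step 6

Remark: the 3'-hydroxyl is pivaloylated before the 5-O-demethylation, so the acylation needs no site selectivity and ring B carries no free phenol next to a methoxy group when BCl3 is used.

**Route**

Step 1
Reactants: 1 3,4,5-trimethoxyphenol
Product: 2 1-(6-hydroxy-2,3,4-trimethoxyphenyl)ethan-1-one
Conditions: AcOH (solvent), BF3·OEt2 (3 equiv), 90 °C, 2 h; then H2O
Reagents that add atoms: acetic acid, CC(=O)O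
Why: BF3-promoted Friedel–Crafts C-acylation at one of the two equivalent, triply activated positions ortho to the phenol oxygen, after which the chelated ketone deactivates the ring toward a second acylation.

Step 2
Reactants: 2 1-(6-hydroxy-2,3,4-trimethoxyphenyl)ethan-1-one; 3 3-hydroxy-4,5-dimethoxybenzaldehyde
Product: 4 (E)-3-(3-hydroxy-4,5-dimethoxyphenyl)-1-(6-hydroxy-2,3,4-trimethoxyphenyl)prop-2-en-1-one
Conditions: KOH (50% aq., 10 equiv), EtOH, rt, 48 h; then 2 M HCl
Reagents that add atoms: none
Why: Claisen–Schmidt aldol condensation in which the aldehyde stays electrophilic because its phenoxide is meta to the formyl group, and E1cB dehydration should give the E-enone.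

Step 3
Reactants: 4 (E)-3-(3-hydroxy-4,5-dimethoxyphenyl)-1-(6-hydroxy-2,3,4-trimethoxyphenyl)prop-2-en-1-one
Product: 7 2-(3-hydroxy-4,5-dimethoxyphenyl)-5,6,7-trimethoxy-4H-chromen-4-one, via flavanone 5 (not isolated), via 3-iodoflavanone 6 (not isolated)
Conditions: I2 (5 mol %), DMSO, 120 °C, 3 h
Reagents that add atoms: none
Why: Iodine-catalysed oxidative cyclization of a 2'-hydroxychalcone (6-endo oxa-Michael closure, α-iodination of the ketone and loss of HI, with DMSO re-oxidizing HI to I2), in which the low iodine loading limits iodination of the electron-rich rings.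

Step 4
Reactants: 7 2-(3-hydroxy-4,5-dimethoxyphenyl)-5,6,7-trimethoxy-4H-chromen-4-one; 8 pivaloyl chloride
Product: 9 2,3-dimethoxy-5-(5,6,7-trimethoxy-4-oxo-4H-chromen-2-yl)phenyl 2,2-dimethylpropanoate
Conditions: Et3N (2 equiv), DMAP (5 mol %), CH2Cl2, 0 °C to rt
Reagents that add atoms: none
Why: DMAP-catalysed esterification of the only free hydroxyl, giving a hindered aryl ester that lowers the electron density of ring B for the anodic step.

Step 5
Reactants: 9 2,3-dimethoxy-5-(5,6,7-trimethoxy-4-oxo-4H-chromen-2-yl)phenyl 2,2-dimethylpropanoate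
Product: 10 5-(5-hydroxy-6,7-dimethoxy-4-oxo-4H-chromen-2-yl)-2,3-dimethoxyphenyl 2,2-dimethylpropanoate
Conditions: BCl3 (1 M in CH2Cl2, 2.5 equiv), CH2Cl2, −78 to 0 °C, 1 h; then H2O
Reagents that add atoms: none
Why: Chelation-directed ether cleavage in which BCl3 bridges the C4 carbonyl and the peri C5 methoxy oxygen in a six-membered chelate and chloride removes that methyl only, the other four methyl ethers and the pivalate having no such assistance at 0 °C.

Step 6
Reactants: 10 5-(5-hydroxy-6,7-dimethoxy-4-oxo-4H-chromen-2-yl)-2,3-dimethoxyphenyl 2,2-dimethylpropanoate; 11 methanol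
Product: 13 2,3-dimethoxy-5-(6,7,8,8-tetramethoxy-4,5-dioxo-5,8-dihydro-4H-chromen-2-yl)phenyl 2,2-dimethylpropanoate, via 8-methoxy phenol 12 (not isolated)
Conditions: graphite anode, Pt cathode, undivided cell, constant current (5 mA cm−2, about 4.2 F mol−1), LiClO4 (0.1 M), 2,6-lutidine (2 equiv), MeOH/MeCN 3:1 (MeOH in large excess), 0 °C
Reagents that add atoms: methanol, CO
Why: Anodic two-electron oxidation of the 5-phenol (proton taken by 2,6-lutidine) gives a phenoxonium ion that a first molecule of methanol (11) captures at C8, the only ring A carbon bearing hydrogen and the position para to the phenol oxygen, and loss of the C8 proton gives the 8-methoxy phenol 12; 12 is oxidized at a lower potential than 10 and its phenoxonium ion is trapped by a second molecule of methanol from the solvent, now ipso at the methoxy-stabilized C8, so that about 4 F per mole and two equivalents of methanol should lead to the 8,8-dimethoxy-5-oxo monoketal 13. The closest known reaction type is the anodic methoxylation of para-unsubstituted phenols and of 4-methoxyphenols to para-quinone monoketals in methanol with LiClO4, applied here to a chelated 5-hydroxyflavone. No ring is closed and no stereocenter is formed, since the two new C8–O bonds place two identical methoxy groups on C8. The step needs ring A to be oxidized before ring B and methanol to enter at C8 instead of ipso at C6: the tetraoxygenated phenol ring should have the lower oxidation potential because ring B is deactivated by its pivalate and by conjugation with the pyranone, and para capture at the unhindered C8 should be preferred over attack at the flanked C6. Oxidation should stop at 13 because ring A is no longer aromatic, and any 13 that is reduced at the cathode only returns 12, which the anode oxidizes again.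

Step 7
Reactants: 13 2,3-dimethoxy-5-(6,7,8,8-tetramethoxy-4,5-dioxo-5,8-dihydro-4H-chromen-2-yl)phenyl 2,2-dimethylpropanoate
Product: 12 5-(5-hydroxy-6,7,8-trimethoxy-4-oxo-4H-chromen-2-yl)-2,3-dimethoxyphenyl 2,2-dimethylpropanoate
Conditions: Zn dust (5 equiv), glacial AcOH/THF 1:4, 0 °C to rt, 30 min
Reagents that add atoms: none
Why: Dissolving-metal reductive aromatization of a quinone monoketal, in which two-electron reduction of the cross-conjugated enedione gives a dienolate that expels one C8 methoxide, so that C5 returns as the chelated phenol and C8 as the methyl ether while the flavone enone and the pivalate should survive the short, cold exposure.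

Step 8
Reactants: 12 5-(5-hydroxy-6,7,8-trimethoxy-4-oxo-4H-chromen-2-yl)-2,3-dimethoxyphenyl 2,2-dimethylpropanoate
Product: 14 Gardenin C, 5-hydroxy-2-(3-hydroxy-4,5-dimethoxyphenyl)-6,7,8-trimethoxy-4H-chromen-4-one
Conditions: K2CO3 (2 equiv), MeOH, rt to 40 °C; then 1 M HCl
Reagents that add atoms: none
Why: Base-mediated transesterification (methanolysis) of the aryl pivalate, driven by the good phenoxide leaving group, under conditions to which the methyl ethers and the chelated 5-hydroxyflavone core are stable.

**Compound list**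

1 | 3,4,5-trimethoxyphenol | COc1cc(O)cc(OC)c1OC | starting material
2 | 1-(6-hydroxy-2,3,4-trimethoxyphenyl)ethan-1-one | CC(=O)c1c(O)cc(OC)c(OC)c1OC | intermediate
3 | 3-hydroxy-4,5-dimethoxybenzaldehyde | COc1cc(C=O)cc(O)c1OC | starting material
4 | (E)-3-(3-hydroxy-4,5-dimethoxyphenyl)-1-(6-hydroxy-2,3,4-trimethoxyphenyl)prop-2-en-1-one | COc1cc(/C=C/C(=O)c2c(O)cc(OC)c(OC)c2OC)cc(O)c1OC | intermediate
5 | 2-(3-hydroxy-4,5-dimethoxyphenyl)-5,6,7-trimethoxychroman-4-one (flavanone, racemic, not isolated) | COc1cc(C2CC(=O)c3c(OC)c(OC)c(OC)cc3O2)cc(O)c1OC | intermediate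
6 | 2-(3-hydroxy-4,5-dimethoxyphenyl)-3-iodo-5,6,7-trimethoxychroman-4-one (3-iodoflavanone, racemic diastereomer mixture, not isolated) | COc1cc(C2Oc3cc(OC)c(OC)c(OC)c3C(=O)C2I)cc(O)c1OC | intermediate
7 | 2-(3-hydroxy-4,5-dimethoxyphenyl)-5,6,7-trimethoxy-4H-chromen-4-one | COc1cc(-c2cc(=O)c3c(OC)c(OC)c(OC)cc3o2)cc(O)c1OC | intermediate
8 | pivaloyl chloride (2,2-dimethylpropanoyl chloride) | CC(C)(C)C(Cl)=O | starting material
9 | 2,3-dimethoxy-5-(5,6,7-trimethoxy-4-oxo-4H-chromen-2-yl)phenyl 2,2-dimethylpropanoate | COc1cc(-c2cc(=O)c3c(OC)c(OC)c(OC)cc3o2)cc(OC(=O)C(C)(C)C)c1OC | intermediate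
10 | 5-(5-hydroxy-6,7-dimethoxy-4-oxo-4H-chromen-2-yl)-2,3-dimethoxyphenyl 2,2-dimethylpropanoate | COc1cc(-c2cc(=O)c3c(O)c(OC)c(OC)cc3o2)cc(OC(=O)C(C)(C)C)c1OC | intermediate
11 | methanol | CO | starting material
12 | 5-(5-hydroxy-6,7,8-trimethoxy-4-oxo-4H-chromen-2-yl)-2,3-dimethoxyphenyl 2,2-dimethylpropanoate (formed in step 6 without isolation, isolated in step 7) | COc1cc(-c2cc(=O)c3c(O)c(OC)c(OC)c(OC)c3o2)cc(OC(=O)C(C)(C)C)c1OC | intermediate
13 | 2,3-dimethoxy-5-(6,7,8,8-tetramethoxy-4,5-dioxo-5,8-dihydro-4H-chromen-2-yl)phenyl 2,2-dimethylpropanoate | COC1=C(OC)C(OC)(OC)C2=C(C1=O)C(=O)C=C(c1cc(OC)c(OC)c(OC(=O)C(C)(C)C)c1)O2 | intermediate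
14 | Gardenin C, 5-hydroxy-2-(3-hydroxy-4,5-dimethoxyphenyl)-6,7,8-trimethoxy-4H-chromen-4-one | COc1cc(-c2cc(=O)c3c(O)c(OC)c(OC)c(OC)c3o2)cc(O)c1OC | target

**Step count**

Total step count: 8. Longest linear sequence: 8 steps (1 to 14).

**Steps most likely to fail**

Step 6. Methanol may enter ring A ipso at C6 instead of at C8, the electron-poor pyranone of the monoketal may add methanol, oxidation may spread to ring B, or the second oxidation may stall so that 10, 12 and 13 are obtained together. Fallback without electrochemistry or dearomatization: setting out from 10, electrophilic bromination with NBS in CH2Cl2/DMF at 0 °C should go to C8, the one free ring A position and para to the phenol, to give 5-(8-bromo-5-hydroxy-6,7-dimethoxy-4-oxo-4H-chromen-2-yl)-2,3-dimethoxyphenyl 2,2-dimethylpropanoate F1. Copper-mediated Ullmann-type methoxylation of F1 with NaOMe and CuBr in MeOH/DMF at 110 °C should then replace bromide by methoxide and cleave the pivalate in the same flask. The branch comes back to the route at the target 14, so steps 7 and 8 are not needed.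

Step 7. The ketal may be hydrolysed by the acid before electron transfer, which would leave a hydroxyl instead of a methoxyl at C8, or reduction may continue into the pyranone enone. Fallback that accepts the hydrolysis: setting out from 13, aqueous HCl in THF should give the quinone 5-(6,7-dimethoxy-4,5,8-trioxo-5,8-dihydro-4H-chromen-2-yl)-2,3-dimethoxyphenyl 2,2-dimethylpropanoate F2. Aqueous Na2S2O4 in THF should reduce it to the hydroquinone 5-(5,8-dihydroxy-6,7-dimethoxy-4-oxo-4H-chromen-2-yl)-2,3-dimethoxyphenyl 2,2-dimethylpropanoate F3. Partial methylation with Me2SO4 (1.05 equiv) and K2CO3 in acetone under argon should then alkylate only the unchelated C8 hydroxyl, and the branch comes back to the route at 12.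

Step 5. A second methyl group may be lost, most likely at C6 next to the newly formed boron chelate, so that the reaction cannot be held at the mono-phenol. Fallback that makes the double cleavage the plan: setting out from 9, AlBr3 in MeCN should remove both the C5 and the C6 methyl groups to give 5-(5,6-dihydroxy-7-methoxy-4-oxo-4H-chromen-2-yl)-2,3-dimethoxyphenyl 2,2-dimethylpropanoate F4. Partial methylation with Me2SO4 (1.0 equiv) and K2CO3 in acetone under argon should then alkylate only the unchelated C6 hydroxyl, and the branch comes back to the route at 10.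

Further compounds
F1 | step 6 | 5-(8-bromo-5-hydroxy-6,7-dimethoxy-4-oxo-4H-chromen-2-yl)-2,3-dimethoxyphenyl 2,2-dimethylpropanoate | COc1cc(-c2cc(=O)c3c(O)c(OC)c(OC)c(Br)c3o2)cc(OC(=O)C(C)(C)C)c1OC
F2 | step 7 | 5-(6,7-dimethoxy-4,5,8-trioxo-5,8-dihydro-4H-chromen-2-yl)-2,3-dimethoxyphenyl 2,2-dimethylpropanoate | COC1=C(OC)C(=O)C2=C(C1=O)C(=O)C=C(c1cc(OC)c(OC)c(OC(=O)C(C)(C)C)c1)O2
F3 | step 7 | 5-(5,8-dihydroxy-6,7-dimethoxy-4-oxo-4H-chromen-2-yl)-2,3-dimethoxyphenyl 2,2-dimethylpropanoate | COc1cc(-c2cc(=O)c3c(O)c(OC)c(OC)c(O)c3o2)cc(OC(=O)C(C)(C)C)c1OC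
F4 | step 5 | 5-(5,6-dihydroxy-7-methoxy-4-oxo-4H-chromen-2-yl)-2,3-dimethoxyphenyl 2,2-dimethylpropanoate | COc1cc(-c2cc(=O)c3c(O)c(O)c(OC)cc3o2)cc(OC(=O)C(C)(C)C)c1OC
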